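**Retrosynthetic overview** (chain numbered C1 = benzylic CH2, C2 = acetoxy carbon, C3–C13 = chain ending in CH2OH)
- Target 9 comes from bis(benzyl ether) 8 by one hydrogenolysis that frees the phenol and the primary alcohol.
- 8 comes from forming the C2–C3 bond by a nickel-catalysed enantioconvergent hydroalkylation. The racemic 1-bromoalkyl acetate 7 (made in the flask from arylacetaldehyde 4 and acetyl bromide) is joined to terminal olefin 6 with a hydrosilane; this one operation forms the bond, sets C2 as (R) and installs the acetate of the target.
- Enabling feature: the acetoxy group O–C(=O)–CH3 on C2. C2 is a former aldehyde carbon that acetyl bromide turns into a radical precursor, the ester carbonyl oxygen binds nickel, and C3–C4 is an unbranched CH2–CH2, i.e. a former terminal vinyl group.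
- 4 comes from benzaldehyde 2 by one-carbon homologation (Wittig, then hydrolysis), and 2 from phenol 1; 6 comes from undec-10-en-1-ol 5 by benzylation.
- No ring is formed; the benzene ring of 1 is carried through unchanged.

Key step: step 5

Assumption: the sense of induction of the nickel/bis(oxazoline) catalyst for this substrate is to be fixed by a test coupling on a model aldehyde; L* below means the ligand antipode that delivers the (R)-acetate.

Step 1
Reactants: 1 3-hydroxy-5-methoxybenzaldehyde
Product: 2 3-(benzyloxy)-5-methoxybenzaldehyde
Conditions: BnBr, K2CO3, DMF, rt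
Reagents that add atoms: benzyl bromide, BrCc1ccccc1
Why: Williamson ether synthesis; the phenoxide formed with K2CO3 should displace bromide from benzyl bromide (SN2) while the aldehyde is inert.

Step 2
Reactants: 2 3-(benzyloxy)-5-methoxybenzaldehyde
Product: 3 1-(benzyloxy)-3-methoxy-5-(2-methoxyethenyl)benzene (E/Z mixture)
Conditions: Ph3P(CH2OMe)Cl, KOtBu, THF, 0 °C to rt
Reagents that add atoms: (methoxymethyl)triphenylphosphonium chloride, COC[P+](c1ccccc1)(c1ccccc1)c1ccccc1.[Cl-]
Why: Wittig olefination with the non-stabilised methoxymethylene ylide should convert the aryl aldehyde into the enol ether; the double-bond geometry is of no consequence and the aryl ethers are inert to the base.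

Step 3
Reactants: 3 1-(benzyloxy)-3-methoxy-5-(2-methoxyethenyl)benzene
Product: 4 2-[3-(benzyloxy)-5-methoxyphenyl]acetaldehyde
Conditions: 2 M aq. HCl, THF, 50 °C; crude aldehyde dried azeotropically and used at once
Reagents that add atoms: water, O
Why: Acid-catalysed enol ether hydrolysis (C-protonation, hemiacetal, loss of methanol) should unmask the arylacetaldehyde, which is not stored because it is prone to self-condensation.

Step 4
Reactants: 5 undec-10-en-1-ol
Product: 6 benzyl undec-10-en-1-yl ether
Conditions: NaH, BnBr, cat. Bu4NI, THF, 0 °C to rt
Reagents that add atoms: benzyl bromide, BrCc1ccccc1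
Why: Williamson ether synthesis of the primary alkoxide with benzyl bromide should proceed cleanly and leaves the terminal olefin untouched.

Step 5
Reactants: 4 2-[3-(benzyloxy)-5-methoxyphenyl]acetaldehyde; 6 benzyl undec-10-en-1-yl ether
Product: 8 (2R)-13-(benzyloxy)-1-[3-(benzyloxy)-5-methoxyphenyl]tridecan-2-yl acetate, via racemic 1-bromoalkyl acetate 7 (not isolated)
Conditions: AcBr (1.0 equiv), CH2Cl2, 0 °C to rt, volatiles removed; then 6 (1.5 equiv), NiBr2·glyme (NiBr2·MeOCH2CH2OMe, 10 mol %), chiral bis(oxazoline) L* (12 mol %), (EtO)3SiH, K3PO4·H2O, iPr2O, 0 °C to rt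
Reagents that add atoms: acetyl bromide, CC(Br)=O
Why: Acetyl bromide should add across the C=O of 4 to give racemic 7; a nickel hydride formed from NiBr2, the silane and phosphate should then insert the terminal olefin of 6 in the anti-Markovnikov sense to a primary alkylnickel, monovalent nickel should abstract bromine from 7 to give the planar α-acetoxyalkyl radical, and capture of this radical by the chiral alkylnickel followed by reductive elimination from trivalent nickel should form the C2–C3 bond. The closest known reaction type is the nickel/bis(oxazoline)-catalysed enantioconvergent hydroalkylation of terminal olefins with racemic 1-bromoalkyl esters (from aliphatic aldehydes and acyl bromides) and a hydrosilane, which gives esters of dialkyl carbinols directly. No ring is closed. The C2 stereocentre is set by the chiral ligand on nickel (catalyst control): both enantiomers of 7 pass through the same radical, and the ester carbonyl oxygen binds nickel so that the radical is held in a defined two-point arrangement when the bond forms. The step needs linear regioselectivity, which the unbranched terminal vinyl group of 6 secures, and it needs cross-coupling to outrun loss of HBr to the enol acetate, hydrodebromination and alkylation of the electron-rich ring, which is favoured by making 7 without any Lewis acid, using it at once and coupling at or below room temperature; the benzyl and methyl ethers are inert.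

Step 6
Reactants: 8 (2R)-13-(benzyloxy)-1-[3-(benzyloxy)-5-methoxyphenyl]tridecan-2-yl acetate
Product: 9 (2R)-13-hydroxy-1-(3-hydroxy-5-methoxyphenyl)tridecan-2-yl acetate
Conditions: H2 (1 atm), Pd(OH)2/C, EtOAc, rt
Reagents that add atoms: none
Why: Hydrogenolysis of both O-benzyl ethers over palladium should free the phenol and the primary alcohol in one operation; the secondary acetate is homobenzylic, not benzylic, and too far from either hydroxyl for acyl migration, so the ester and the C2 configuration should remain.

**Compound list**
1 | 3-hydroxy-5-methoxybenzaldehyde | COc1cc(O)cc(C=O)c1 | starting material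
2 | 3-(benzyloxy)-5-methoxybenzaldehyde | COc1cc(OCc2ccccc2)cc(C=O)c1 | intermediate
3 | 1-(benzyloxy)-3-methoxy-5-(2-methoxyethenyl)benzene (E/Z mixture) | COC=Cc1cc(OC)cc(OCc2ccccc2)c1 | intermediate
4 | 2-[3-(benzyloxy)-5-methoxyphenyl]acetaldehyde | COc1cc(OCc2ccccc2)cc(CC=O)c1 | intermediate
5 | undec-10-en-1-ol | C=CCCCCCCCCCO | starting material
6 | benzyl undec-10-en-1-yl ether | C=CCCCCCCCCCOCc1ccccc1 | intermediate
7 | racemic 2-[3-(benzyloxy)-5-methoxyphenyl]-1-bromoethyl acetate (not isolated) | CC(=O)OC(Br)Cc1cc(OC)cc(OCc2ccccc2)c1 | intermediate
8 | (2R)-13-(benzyloxy)-1-[3-(benzyloxy)-5-methoxyphenyl]tridecan-2-yl acetate | COc1cc(OCc2ccccc2)cc(C[C@@H](CCCCCCCCCCCOCc2ccccc2)OC(C)=O)c1 | intermediate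
9 | (2R)-13-hydroxy-1-(3-hydroxy-5-methoxyphenyl)tridecan-2-yl acetate | COc1cc(O)cc(C[C@@H](CCCCCCCCCCCO)OC(C)=O)c1 | target

**Step count and risks**
Total step count: 6. Longest linear sequence: 5 steps (1 → 2 → 3 → 4 → 8 → 9).

Steps most likely to fail:

1. Step 5. Loss of HBr from the bromoacetate to the styrenyl enol acetate, alkylation of the electron-rich ring by the bromoacetate, or weak facial discrimination with the small acetyl group could erode yield or enantiopurity. The fallback sets out from 6 and 4 and comes back at 8, forming the same bond by a polar addition and adding the acetate afterwards. Olefin 6 would be hydroborated with Et2BH (from BH3·SMe2 and BEt3) to [11-(benzyloxy)undecyl]diethylborane F1. Boron–zinc exchange with neat Et2Zn would turn this into bis[11-(benzyloxy)undecyl]zinc F2. Addition of the zinc reagent to aldehyde 4 in toluene at −20 °C with Ti(OiPr)4 and a catalytic amount of trans-1,2-bis(trifluoromethanesulfonamido)cyclohexane should give (2R)-13-(benzyloxy)-1-[3-(benzyloxy)-5-methoxyphenyl]tridecan-2-ol F3. The ligand antipode that gives the (R)-alcohol is expected to be the (1S,2S)-form by analogy with simple aldehydes, to be confirmed on a model. Acetylation (Ac2O, pyridine, DMAP, CH2Cl2) then returns to 8.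

2. Step 3. Acid-promoted self-aldol condensation or ring alkylation of the electron-rich arylacetaldehyde could occur during the hydrolysis. The fallback sets out from 2 and comes back at 4, forming the aldehyde under non-acidic conditions. Wittig methylenation of 2 (Ph3PCH3Br, KOtBu, THF) should give 1-(benzyloxy)-3-ethenyl-5-methoxybenzene F4. Hydroboration with 9-BBN in THF should give 9-{2-[3-(benzyloxy)-5-methoxyphenyl]ethyl}-9-borabicyclo[3.3.1]nonane F5, which is oxidised in the same flask (NaOH, H2O2) to 2-[3-(benzyloxy)-5-methoxyphenyl]ethan-1-ol F6. Oxidation with Dess–Martin periodinane buffered with NaHCO3 in CH2Cl2 then gives 4 just before use.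

3. Step 6. Slow cleavage of the aliphatic benzyl ether, catalyst poisoning by nickel or silicon residues, or partial ring saturation under forcing conditions could occur. The fallback sets out from 8 and comes back at 9 directly. It replaces hydrogenolysis by Lewis-acid debenzylation with BCl3 and pentamethylbenzene as cation scavenger in CH2Cl2 at −78 °C, conditions under which alkyl acetates and aryl methyl ethers should survive. No new compound is made.

Further compounds
F1 | step 5 | [11-(benzyloxy)undecyl]diethylborane | CCB(CC)CCCCCCCCCCCOCc1ccccc1
F2 | step 5 | bis[11-(benzyloxy)undecyl]zinc | C(CCCCCCCCCCOCc1ccccc1)[Zn]CCCCCCCCCCCOCc1ccccc1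
F3 | step 5 | (2R)-13-(benzyloxy)-1-[3-(benzyloxy)-5-methoxyphenyl]tridecan-2-ol | COc1cc(OCc2ccccc2)cc(C[C@@H](CCCCCCCCCCCOCc2ccccc2)O)c1
F4 | step 3 | 1-(benzyloxy)-3-ethenyl-5-methoxybenzene | COc1cc(OCc2ccccc2)cc(C=C)c1
F5 | step 3 | 9-{2-[3-(benzyloxy)-5-methoxyphenyl]ethyl}-9-borabicyclo[3.3.1]nonane | COc1cc(OCc2ccccc2)cc(CCB2C3CCCC2CCC3)c1
F6 | step 3 | 2-[3-(benzyloxy)-5-methoxyphenyl]ethan-1-ol | COc1cc(OCc2ccccc2)cc(CCO)c1
F0 | step 6 | none | none
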